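**Plan**

- Retrosynthesis: the O7–methyl bond and the O3'–benzyl protecting group are handled last. Ring A is then cut at C7–C8 and C5–C6, which gives ethyl acetate and a 6‑aryl‑4‑pyranone carrying CH2OMe and CO2Me on adjacent carbons. The pyranone is cut at its acyl C–C bond and its ring O–C(aryl) bond into methyl 4‑methoxyacetoacetate and an arylpropioloyl chloride.
- Enabling feature: in the target, C8 (OMe) sits on the oxygen‑bearing fusion carbon C8a and C5 (OH) on C4a. A pyranone with the methoxymethyl group on the future C8a and the ester on the future C4a can therefore only give the 5,7,8 pattern, never 5,6,7.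
- Forward order: ring B is bought as 3‑hydroxy‑4,5‑dimethoxybenzaldehyde and homologated to the ynoyl chloride. Ring C (the pyranone) is closed next by C‑acylation and 6‑endo‑dig oxa‑Michael addition. Ring A is annulated last by lateral Claisen acylation and Dieckmann closure, followed by 7‑O‑methylation and debenzylation.
- Stereochemistry: the target is achiral; the only sp3 centre on the way (C8 of the Claisen intermediate) is lost on aromatisation.

Key step: step 6

Remark: flavone numbering is used throughout (O1, aryl‑bearing C2, carbonyl C4, fusion carbons C4a and C8a); LiN(iPr)2 is taken as a commercial THF solution.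

**Route**

Step 1
Reactants: 1 3-hydroxy-4,5-dimethoxybenzaldehyde
Product: 2 3-(benzyloxy)-4,5-dimethoxybenzaldehyde
Conditions: BnBr, K2CO3, DMF, rt
Reagents that add atoms: benzyl bromide, BrCc1ccccc1
Why: Williamson ether synthesis, in which the phenoxide made by K2CO3 is the only nucleophile and the aldehyde is inert.

Step 2
Reactants: 2 3-(benzyloxy)-4,5-dimethoxybenzaldehyde
Product: 3 1-(benzyloxy)-5-(2,2-dibromoethenyl)-2,3-dimethoxybenzene
Conditions: CBr4, PPh3, CH2Cl2, 0 °C
Reagents that add atoms: carbon tetrabromide, BrC(Br)(Br)Br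
Why: Corey–Fuchs (Ramirez) dibromo-olefination, a Wittig reaction of the ylide formed in the flask from CBr4 and PPh3, which leaves aryl ethers untouched.

Step 3
Reactants: 3 1-(benzyloxy)-5-(2,2-dibromoethenyl)-2,3-dimethoxybenzene
Product: 5 3-[3-(benzyloxy)-4,5-dimethoxyphenyl]prop-2-ynoic acid, via lithium arylacetylide 4 (not isolated)
Conditions: n-BuLi (2.2 equiv), THF, −78 °C; CO2, −78 °C → rt; aq. HCl
Reagents that add atoms: carbon dioxide, O=C=O
Why: second stage of the Corey–Fuchs sequence, in which bromine–lithium exchange, Fritsch–Buttenberg–Wiechell rearrangement and deprotonation give the lithium acetylide, which is carboxylated by CO2.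

Step 4
Reactants: 5 3-[3-(benzyloxy)-4,5-dimethoxyphenyl]prop-2-ynoic acid
Product: 6 3-[3-(benzyloxy)-4,5-dimethoxyphenyl]prop-2-ynoyl chloride
Conditions: (COCl)2, DMF (cat.), CH2Cl2, 0 °C → rt; volatiles removed, used crude
Reagents that add atoms: oxalyl chloride, O=C(Cl)C(Cl)=O
Why: acid chloride formation through the chloroiminium (Vilsmeier-type) catalyst, which should be clean for an arylpropiolic acid that has no α-hydrogen if the mixture is kept cold and freed of HCl quickly.

Step 5
Reactants: 6 3-[3-(benzyloxy)-4,5-dimethoxyphenyl]prop-2-ynoyl chloride; 7 methyl 4-methoxy-3-oxobutanoate (methyl 4-methoxyacetoacetate)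
Product: 9 methyl 6-[3-(benzyloxy)-4,5-dimethoxyphenyl]-2-(methoxymethyl)-4-oxo-4H-pyran-3-carboxylate, via C-acylated ynone ketoester 8 (not isolated)
Conditions: MgCl2, Et3N, MeCN, 0 °C; then 6 in CH2Cl2, 0 °C → rt; 45 °C; aq. HCl
Reagents that add atoms: none
Why: magnesium-mediated C-acylation of a β-keto ester by an acid chloride (Rathke conditions) followed by 6-endo-dig oxa-Michael addition of the methoxyacetyl enol oxygen to the ynone, the classical way from acetoacetate enolates and arylpropioloyl chlorides to 6-aryl-4-pyranone-3-carboxylates.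

Step 6
Reactants: 9 methyl 6-[3-(benzyloxy)-4,5-dimethoxyphenyl]-2-(methoxymethyl)-4-oxo-4H-pyran-3-carboxylate; 10 ethyl acetate
Product: 12 3'-benzyloxy-5,7-dihydroxy-8,4',5'-trimethoxyflavone, via lateral Claisen methyl ketone 11 (not isolated)
Conditions: LiN(iPr)2 (1.1 equiv), THF, −78 °C; 10 (1.2 equiv), −78 → 0 °C; LiN(iPr)2 (2.5 equiv), −78 °C → rt; 1 M HCl
Reagents that add atoms: none
Why: Proposed new method: LiN(iPr)2 removes a proton from the methoxymethyl carbon of 9, whose anion is delocalised through the ring onto the C4 carbonyl and the ester, and this lateral anion attacks ethyl acetate (Claisen condensation, C7–C8 bond) to give methyl ketone 11 as its stabilised enolate; the second charge of base forms the terminal enolate of that ketone, which adds to the neighbouring ring ester (Dieckmann condensation, C5–C6 bond), and the cyclic triketone tautomerises to the resorcinol-type ring A. The closest known reactions are the acylation of ortho-toluate lateral anions by esters with Claisen closure to 1,3-dihydroxynaphthalenes and the related annulation of 2-methylchromone-3-carboxylates to xanthones, neither of which has been run on a monocyclic 2-(alkoxymethyl)-4-pyranone-3-carboxylate. Ring A closes in a 6-exo-trig mode onto the ester carbonyl. No stereocentre is created, because the CH(OMe) centre of 11 is transient and becomes the aromatic C8. The step needs site selectivity in the deprotonation (lateral CH2 instead of the ring C–H or addition to the pyranone) and carbon instead of oxygen acylation, which the vinylogous acidity of the CH2OMe group, the hindered amide base at −78 °C and the drain of only the C-acylated product into a stable enolate should secure, while the 5,7,8 pattern is fixed by connectivity because the methoxy carbon is already bonded to the future C8a and the ester carbon to the future C4a. Adding the ester after one equivalent of base and the excess base only afterwards keeps ethyl acetate from being consumed as its own enolate.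

Step 7
Reactants: 12 3'-benzyloxy-5,7-dihydroxy-8,4',5'-trimethoxyflavone
Product: 13 3'-benzyloxy-5-hydroxy-7,8,4',5'-tetramethoxyflavone
Conditions: Me2SO4 (1.1 equiv), K2CO3, acetone, reflux
Reagents that add atoms: dimethyl sulfate, COS(=O)(=O)OC
Why: Williamson methylation that should be selective because the 7-hydroxyl is the most acidic phenol (vinylogous to the C4 carbonyl) while the 5-hydroxyl is held in a hydrogen bond to that carbonyl and reacts far more slowly.

Step 8
Reactants: 13 3'-benzyloxy-5-hydroxy-7,8,4',5'-tetramethoxyflavone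
Product: 14 5,3'-dihydroxy-7,8,4',5'-tetramethoxyflavone
Conditions: H2 (1 atm), 10% Pd/C, EtOAc–MeOH, rt
Reagents that add atoms: none
Why: catalytic hydrogenolysis of the benzyl aryl ether, under which the methyl ethers and the C2=C3 bond of the flavone (part of a vinylogous ester) should stay intact at 1 atm and room temperature.

**Compound list**

1 | 3-hydroxy-4,5-dimethoxybenzaldehyde | COc1cc(C=O)cc(O)c1OC | starting material
2 | 3-(benzyloxy)-4,5-dimethoxybenzaldehyde | COc1cc(C=O)cc(OCc2ccccc2)c1OC | intermediate
3 | 1-(benzyloxy)-5-(2,2-dibromoethenyl)-2,3-dimethoxybenzene | COc1cc(C=C(Br)Br)cc(OCc2ccccc2)c1OC | intermediate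
4 | lithium [3-(benzyloxy)-4,5-dimethoxyphenyl]acetylide | COc1cc(C#C[Li])cc(OCc2ccccc2)c1OC | intermediate (not isolated)
5 | 3-[3-(benzyloxy)-4,5-dimethoxyphenyl]prop-2-ynoic acid | COc1cc(C#CC(=O)O)cc(OCc2ccccc2)c1OC | intermediate
6 | 3-[3-(benzyloxy)-4,5-dimethoxyphenyl]prop-2-ynoyl chloride | COc1cc(C#CC(=O)Cl)cc(OCc2ccccc2)c1OC | intermediate
7 | methyl 4-methoxy-3-oxobutanoate (methyl 4-methoxyacetoacetate) | COCC(=O)CC(=O)OC | starting material
8 | methyl 5-[3-(benzyloxy)-4,5-dimethoxyphenyl]-2-(methoxyacetyl)-3-oxopent-4-ynoate (enolised) | COCC(=O)C(C(=O)OC)C(=O)C#Cc1cc(OC)c(OC)c(OCc2ccccc2)c1 | intermediate (not isolated)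
9 | methyl 6-[3-(benzyloxy)-4,5-dimethoxyphenyl]-2-(methoxymethyl)-4-oxo-4H-pyran-3-carboxylate | COCc1oc(-c2cc(OC)c(OC)c(OCc3ccccc3)c2)cc(=O)c1C(=O)OC | intermediate
10 | ethyl acetate | CCOC(C)=O | starting material
11 | methyl 6-[3-(benzyloxy)-4,5-dimethoxyphenyl]-2-(1-methoxy-2-oxopropyl)-4-oxo-4H-pyran-3-carboxylate (racemic, present as its enolate) | COC(C(C)=O)c1oc(-c2cc(OC)c(OC)c(OCc3ccccc3)c2)cc(=O)c1C(=O)OC | intermediate (not isolated)
12 | 3'-benzyloxy-5,7-dihydroxy-8,4',5'-trimethoxyflavone (2-[3-(benzyloxy)-4,5-dimethoxyphenyl]-5,7-dihydroxy-8-methoxy-4H-chromen-4-one) | COc1cc(-c2cc(=O)c3c(O)cc(O)c(OC)c3o2)cc(OCc2ccccc2)c1OC | intermediate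
13 | 3'-benzyloxy-5-hydroxy-7,8,4',5'-tetramethoxyflavone | COc1cc(-c2cc(=O)c3c(O)cc(OC)c(OC)c3o2)cc(OCc2ccccc2)c1OC | intermediate
14 | 5,3'-dihydroxy-7,8,4',5'-tetramethoxyflavone | COc1cc(-c2cc(=O)c3c(O)cc(OC)c(OC)c3o2)cc(O)c1OC | target

**Step count and risks**

Total step count: 8. Longest linear sequence: 8 steps (1 → 14); compounds 7 and 10 are bought.

Steps most likely to fail:

1. Step 6 (lateral Claisen acylation and Dieckmann closure). The stabilised lateral anion may acylate too slowly with an unactivated, enolisable ester. The base may instead metalate the ring C–H or add to the pyranone with ring opening. The dianion may also fail to adopt the geometry that brings the terminal carbanion next to the ester. The fallback uses known chemistry and buys ring A instead of building it. It sets out from aldehyde 2. Claisen–Schmidt condensation of 2 with purchased 1-(2-hydroxy-3,4,6-trimethoxyphenyl)ethanone F1 (KOH, EtOH, rt) should give (E)-3-[3-(benzyloxy)-4,5-dimethoxyphenyl]-1-(2-hydroxy-3,4,6-trimethoxyphenyl)prop-2-en-1-one F2. I2 (cat.) in DMSO at 130 °C should close and dehydrogenate this chalcone to 3'-benzyloxy-5,7,8,4',5'-pentamethoxyflavone F3. BCl3 with pentamethylbenzene in CH2Cl2 (−78 → 0 °C) should then cleave the chelation-activated 5-O-methyl group and the benzyl ether together, so the sequence rejoins the route at target 14. The oxygen pattern comes from the acetophenone, and the cold Lewis-acid dealkylation avoids the hot protic acid that would allow Wessely–Moser equilibration to the 5,6,7 isomer.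

2. Step 5 (C-acylation and pyranone closure). The magnesium enolate may be acylated on oxygen, the enol may close 5-exo-dig to a furanone, or amine or chloride may add to the ynone before ring closure. The fallback works at the alkene oxidation level and sets out from aldehyde 2. Knoevenagel–Doebner condensation with malonic acid (pyridine, piperidine, 90 °C) should give (E)-3-[3-(benzyloxy)-4,5-dimethoxyphenyl]prop-2-enoic acid F4, and oxalyl chloride its robust acid chloride (E)-3-[3-(benzyloxy)-4,5-dimethoxyphenyl]prop-2-enoyl chloride F5. MgCl2/Et3N acylation of 7 should give methyl (E)-5-[3-(benzyloxy)-4,5-dimethoxyphenyl]-2-(methoxyacetyl)-3-oxopent-4-enoate F6. Here the enol oxygen can only close by 6-endo-trig oxa-Michael addition, to racemic methyl 2-[3-(benzyloxy)-4,5-dimethoxyphenyl]-6-(methoxymethyl)-4-oxo-3,4-dihydro-2H-pyran-5-carboxylate F7. I2 (cat.) in DMSO at 120 °C should dehydrogenate this, as in chalcone-to-flavone oxidations, and the sequence comes back at pyranone 9.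

3. Step 4 (ynoyl chloride). HCl may add across the electron-rich triple bond, or the acid chloride may decompose on concentration. The fallback transfers the acyl group without any acid chloride and sets out from acid 5. 1,1'-Carbonyldiimidazole in THF at rt should give 1-{3-[3-(benzyloxy)-4,5-dimethoxyphenyl]prop-2-ynoyl}-1H-imidazole F8 with no HCl present. This is added to the magnesium enolate of 7 (MgCl2, Et3N, MeCN) in a Masamune-type C-acylation; the acylated ketoester 8 then cyclises as in step 5 and the sequence comes back at pyranone 9.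

**Further compounds**

F1 | step 6 | 1-(2-hydroxy-3,4,6-trimethoxyphenyl)ethanone (purchased) | CC(=O)c1c(O)c(OC)c(OC)cc1OC
F2 | step 6 | (E)-3-[3-(benzyloxy)-4,5-dimethoxyphenyl]-1-(2-hydroxy-3,4,6-trimethoxyphenyl)prop-2-en-1-one | COc1cc(/C=C/C(=O)c2c(O)c(OC)c(OC)cc2OC)cc(OCc2ccccc2)c1OC
F3 | step 6 | 3'-benzyloxy-5,7,8,4',5'-pentamethoxyflavone | COc1cc(-c2cc(=O)c3c(OC)cc(OC)c(OC)c3o2)cc(OCc2ccccc2)c1OC
F4 | step 5 | (E)-3-[3-(benzyloxy)-4,5-dimethoxyphenyl]prop-2-enoic acid | COc1cc(/C=C/C(=O)O)cc(OCc2ccccc2)c1OC
F5 | step 5 | (E)-3-[3-(benzyloxy)-4,5-dimethoxyphenyl]prop-2-enoyl chloride | COc1cc(/C=C/C(Cl)=O)cc(OCc2ccccc2)c1OC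
F6 | step 5 | methyl (E)-5-[3-(benzyloxy)-4,5-dimethoxyphenyl]-2-(methoxyacetyl)-3-oxopent-4-enoate | COCC(=O)C(C(=O)OC)C(=O)/C=C/c1cc(OC)c(OC)c(OCc2ccccc2)c1
F7 | step 5 | methyl 2-[3-(benzyloxy)-4,5-dimethoxyphenyl]-6-(methoxymethyl)-4-oxo-3,4-dihydro-2H-pyran-5-carboxylate (racemic) | COCC1=C(C(=O)OC)C(=O)CC(c2cc(OC)c(OC)c(OCc3ccccc3)c2)O1
F8 | step 4 | 1-{3-[3-(benzyloxy)-4,5-dimethoxyphenyl]prop-2-ynoyl}-1H-imidazole | COc1cc(C#CC(=O)n2ccnc2)cc(OCc2ccccc2)c1OC
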